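A small charge, 0.10 M of substrate against 0.0950 M of partner, makes intermediate, and the second reagent then turns intermediate into product. I turned each constant into a time at the charged amounts.

substrate 0.10 M; partner 0.0950 M; second reagent 0.120 M; time 40 min
    substrate + partner → intermediate (k1 = 0.209 L mol⁻¹ min⁻¹)
    second reagent + intermediate → product (k2 = 0.0738 L mol⁻¹ min⁻¹)
- the reaction counts as stopped when no species that holds the substrate changes by six tenths of a point or more over the second half of the time
- run time (flask): 40 min
- which holds at 40 min: what has brought the reaction to rest, or that it has not come to rest (all of the substrate has reacted / the partner has run out first / it is still moving / the second reagent has run out first / forward and back rates have come level)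
- the product standing at 40 min, as a percentage of the substrate charged

The first step's time constant, one over its constant times the partner charge, was 50.4 min. The second step's, one over its constant times the second reagent charge, I called the product clock: 113 min. Each minute, with the second reagent at its charge, product gains the standing intermediate divided by this clock.

I treated substrate as equal to partner, so the amount converted by the first step followed a hyperbola in u, the time over the first time constant:

u = 0.794
converted at the end = partner × u / (1 + u) = 0.0421 M
mean converted over the run = partner × (1 − ln(1 + u) / u) = 0.0251 M

At half the time the hyperbola gave 0.0270 M converted, so by this estimate the second half still moved 15.1% of the substrate charged, and I committed to a flask still moving. Mean converted × time / clock gave product of 8.88%.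

The weak link was counting as intermediate what had already become product. I took product as rising with time squared, which makes its average a third of its end value, and I took that off the mean:

product = 8.88% / (1 + time / (3 × clock)) = 7.95%

The forecast said it is still moving, with product at 7.9%, between 7.5% and 8.3%. Its grounds: “neither the partner nor the second reagent has run out”.

The simulation gave it is still moving, with product at 7.92%. Run backward, the clock turned that yield into a mean intermediate of 22.4% of the substrate charged in this flask, with the second reagent held at its charge; the intermediate read 25.6% at 20.0 min. A neighbouring flask, like this one but with 0.20 M of second reagent, had a clock shorter than this flask's, 67.8 min, and the same reckoning, on the same mean converted, gave 12.4%. That neighbouring flask ended with substrate at 56.2%, intermediate at 31.5% and product at 12.2%.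

(All constants were set for the occasion; the run is a simulation.)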